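All runs come from a simulation with made-up constants, and the scatter is random.

The target has to come out of the solid substrate, so in a repeat of this run I watch how fast the solid goes, per litre and not as a percentage of the charge.

all flasks: gas phase 14 mM (held)
- birch: solid substrate 0.10 M; run made earlier
- elm: solid substrate 0.15 M; run made earlier
- flask: solid substrate 0.20 M; time 6.0 min

| run | time / min | target / % | solid substrate / % |
|---|---|---|---|
| birch | 0.200 | 0.4 | 99.8 |
| birch | 0.500 | 0.9 | 98.9 |
| birch | 1.00 | 1.3 | 97.2 |
| birch | 1.50 | 2.0 | 93.7 |
| birch | 2.00 | 3.0 | 92.6 |
| birch | 3.00 | 5.1 | 89.0 |
| birch | 4.00 | 7.0 | 86.7 |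
| elm | 0.500 | 0 | 97.8 |
| elm | 1.00 | 0.8 | 98.2 |
| elm | 1.50 | 1.5 | 95.4 |
| elm | 2.00 | 2.5 | 96.4 |
| elm | 2.50 | 3.2 | 94.2 |
| elm | 3.00 | 3.0 | 93.2 |
| elm | 4.00 | 5.6 | 91.5 |

(standard deviation of a reading: 0.5 percentage points)

- as a solid, counted per litre of solution: solid substrate
- the numbers in the tables scatter by 0.5 percentage points (one standard deviation)
- at the start none of the solid substrate is in solution
- at the start none of the gas phase is in solution

- north-east: doubling the transfer coefficient of the gas phase, all else as stated
- east: doubling the solubility of the solid substrate, all else as stated
- north: doubling the dissolution coefficient of the solid substrate, all else as stated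
- west: doubling the saturation concentration of gas phase, all else as stated

* the target standing at 6.0 min, as a percentage of the solid substrate charged
* the change that raises the amount of target at 6.0 min, in percent of the solid substrate charged most ("none" if none brings more than 2 percentage points) (north-east / east / north / west / none)
* amount of target at 6.0 min, in percent of the solid substrate charged, after north-east

I put the last reading of each earlier run into concentrations:

- birch, 0.10 M charged, by 4.00 min: solid lost 13.3 mM, c(target) 7.00 mM
- elm, 0.15 M charged, by 4.00 min: solid lost 12.7 mM, c(target) 8.40 mM

The charge goes up from birch to elm, but the solid lost stays about level. So I replace both curves by one straight line and carry its slope, the solid pace, meaning solid lost per litre per minute: 3.26 mM min⁻¹. In these two runs it is zero-order in the charge. The line is a fair stand-in, since at 2.00 min it gives 6.52 mM where birch reads 7.40 mM.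

The target column gives the share of the lost solid found as target, 0.526 in birch and 0.661 in elm, with a mean of 0.593.

For the flask at 6.0 min the pace gives 19.5 mM of solid lost, or 9.77% of its charge. If the share holds, I reckon 5.79% of target. North-east acts on the gas and the pace I carry is a pace of the solid, so I give north-east the same figure, and I look to east or north, the two changes that act on the solid.

The forecast says 6.2%, a figure above mine, with west as the best change and 8.5% after north-east, and it holds that “the solid charge doesn't matter”.

The flask gives 4.33%, the best change is east at 4.6 percentage points, and north-east gives 4.26%.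

    starting material + dissolved gas → target (k = 82.8 L mol⁻¹ min⁻¹)
    solid substrate ⇌ starting material, rate k2*(cs2 - [starting material]) while solid is left; crystals form when [starting material] > cs2 (solubility = 13.0 mM, k = 0.314 min⁻¹)
    gas phase ⇌ dissolved gas, rate k3*(csat - [dissolved gas]) (kL = 2.58 min⁻¹)
    dissolved gas + target → over-reaction product (k = 5.80 L mol⁻¹ min⁻¹)
    dissolved gas + target → over-reacted product (k = 16.3 L mol⁻¹ min⁻¹)

At 6.00 min the flask's solid stands at 90.3%, and the pace said 90.2%. The target there is 8.67 mM, a share of 0.444 of the reckoned loss, and over-reacted product stands at 2.80%. A neighbour flask is charged with 0.050 M and read at the same time. The same pace takes 39.0% of that charge and leaves 61.0%, and the solid in that neighbour flask stands at 61.2%.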